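The data are calculated for an exercise; noise was put on by code.

What ratio of target to isomer of the product A stands in the flask at 3.0 s and at 6.0 min, and which of the two leads at the later time?

| setting | larch | oak | flask |
|---|---|---|---|
| solid substrate | 0.50 mM | 2 mM | 1.0 mM |
| remark | run made earlier | run made earlier |  |
| time |  |  | 6.0 min |

- larch (time / min: target / %, isomer of the product A / %): 0.667: 42, 10; 2.00: 94, 2; 3.00: 91, 3; 5.00: 91, 3; 8.00: 90, 4
- oak (time / min: target / %, isomer of the product A / %): 0.500: 6, 4; 1.00: 16, 3; 2.00: 39, 3; 4.00: 77, 2; 8.00: 96, 0

(each reading ± 1.5 percentage points)

- for target the crystals are counted in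
- as a solid, counted per litre of solution: solid substrate, crystals
- candidate steps: starting material <-> target; target <-> isomer of the product A; target <-> isomer of the product B; isomer of the product A <-> starting material; solid substrate <-> starting material; crystals <-> target
- at the start none of the solid substrate is in solution

- ratio of target to isomer of the product A at 3.0 s
- ratio of target to isomer of the product A at 6.0 min
- which of target and isomer of the product A there is more of at 6.0 min

- From oak up to 4.00 min, solid goes into solution at about 0.395 mM min⁻¹, so I reckon the flask's charge dissolved after 2.53 min, well before 6.0 min. The late ratio is what you can reckon.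
- Larch from 3.00 min on reads target at 90.7 % and, as a mean of its readings, 0.0167 mM of isomer of the product A: call this the floor, the late [isomer of the product A] in mM, a level read from scattered readings, with time dropped out.
- Extreme one: with no crystals, the late share of isomer of the product A stays fixed, and the flask repeats larch's ratio of 27.2.
- Extreme two: crystals hold dissolved target steady, so the floor stays fixed in mM (thermodynamic control with a solid present), and the ratio grows with charge to 54.4.
- Oak separates them: extreme one predicts 3.33 % at its last reading, extreme two 0.833 %, and oak read 0 % with a scatter of 1.5 percentage points. I therefore place the flask at extreme two, with target leading.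
- For 3.0 s no reading stands close. Oak's earliest gives 1.50 at 0.500 min, and I expect less than that.
- The forecast gave 0.9, 35 and target ahead, saying “Whether 1 mM crystallises is uncertain”.
- The flask gives 0.569, 53.8 and target ahead, with 94.8 % against 1.76 %.

    starting material ⇌ target (K = 4.70, k = 0.226 s⁻¹)
    target ⇌ isomer of the product A (K = 0.653, k = 0.0817 s⁻¹)
    target ⇌ isomer of the product B (K = 1.76, k = 0.00443 s⁻¹)
    isomer of the product A ⇌ starting material (k = 0.200 s⁻¹)
    solid substrate ⇌ starting material, rate k5*(cs5 - [starting material]) while solid is left; crystals form when [starting material] > cs5 (solubility = 0.200 mM, k = 0.0387 s⁻¹)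
    crystals ⇌ target, rate k6*(cs6 - [target]) while solid is left; crystals form when [target] > cs6 (solubility = 0.0270 mM, k = 3.31 s⁻¹)

- In the flask, isomer of the product A ends at 0.0176 mM, beside my floor of 0.0167 mM. The half-life of dissolved target by the forward rate of its turning into isomer of the product A alone, 0.14 min at 1.19 min, is short against 6.0 min, and the equilibrium constant of that step times the solubility of target gives 0.0176 mM.
- In a neighbour flask charged with 1.7 mM of solid substrate, the floor gives isomer of the product A a share of 0.982 % and a ratio of target to it of 92.3. That neighbour flask computes to 1.04 % and 93.5 at 6.0 min.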